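Charge a closed, stirred vessel with the racemic substrate pair, the undissolved solid reagent and the single-handed free catalyst, and hold it at one temperature.

| flask | left-handed substrate | right-handed substrate | solid reagent | free catalyst | temperature | remark | time |
|---|---|---|---|---|---|---|---|
| delta | 40 mM | 40 mM | 54 mM | 1.7 mM | 105 °C | run made earlier |  |
| midnight | 27 mM | 27 mM | 54.0 mM | 1.7 mM | 105 °C |  | 40 min |
| summer | 27 mM | 27 mM | 54.0 mM | 1.7 mM | 90 °C |  | 40 min |

delta run (percent of the left-handed substrate and right-handed substrate together charged)

| time / min | left-handed product / % | left-handed substrate / % |
|---|---|---|
| 1.50 | 0.5 | 49.6 |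
| 3.00 | 0.2 | 49.3 |
| 5.00 | 1.3 | 48.7 |
| 6.00 | 1.5 | 48.4 |
| 8.00 | 1.9 | 47.5 |
| 10.0 | 2.9 | 47.3 |
| 12.0 | 3.2 | 46.7 |

(readings scatter by 0.3 percentage points)

- the flask that comes out highest in amount of left-handed product, in percent of the left-handed substrate and right-handed substrate together charged, or "all alike" when all lie within 1.5 percentage points (midnight / summer / all alike)
- left-handed product at the end, in percent of the left-handed substrate and right-handed substrate together charged, midnight
- left-handed product at the end, in percent of the left-handed substrate and right-handed substrate together charged, summer

- free catalyst is single-handed; left-handed substrate and right-handed substrate are mirror images of each other, charged as a racemate, each of them at the stated concentration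
- given per volume of solution although it is solid: solid reagent
- candidate steps: free catalyst -> spent catalyst; solid reagent <-> partner; partner + free catalyst + right-handed substrate -> free catalyst + right-handed product; partner + free catalyst + left-handed substrate -> free catalyst + left-handed product; partner <-> dormant form
- at the start none of the solid reagent is in solution
- the earlier runs do not show what temperature does; that part of a forecast is a guess

Start from the last line of the delta run. Call the delta pace the share of the charge turned into left-handed product per minute: 0.00267 min⁻¹, a reading with its scatter.

The rise looks straight, yet left-handed substrate fell by 3.3 percentage points meanwhile, and its product step consumes it, so the rise ought to bend. Reckon the bend. If the pace follows left-handed substrate, by the last reading it has sagged by 6.60%, and the line loses half of that: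

3.2% × 6.60% / 2 = 0.11 points

That is less than the scatter of 0.3 points, so these readings do not tell the bend from a straight line.

Over 40 min the bend counts. Hold the pace for midnight, which has the same catalyst, solid and temperature but less substrate, and go round twice:

first round: 0.00267 min⁻¹ × 40 min = 10.7%

second round: 10.7% × (1 − 10.7%) = 9.53%

The bracket is my estimate of the mean share of left-handed substrate left during the run. My figure for midnight is 9.53%. The earlier runs do not show what temperature does, so for summer any figure is a guess.

The forecast gives 8.5% for midnight, lower than my figure, and 3.8% for summer, this one on “a guessed activation energy”, and picks midnight.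

The flasks give 6.09% in midnight and 16.3% in summer, so summer comes out higher.

    free catalyst → spent catalyst (k = 6.40 × 10⁻⁴ s⁻¹, Ea = 99.0 kJ mol⁻¹)
    solid reagent ⇌ partner, rate k2*(cs2 - [partner]) while solid is left; crystals form when [partner] > cs2 (solubility = 15.0 mM, k = 0.00180 s⁻¹)
    partner + free catalyst + right-handed substrate → free catalyst + right-handed product (k = 35.0 L² mol⁻² s⁻¹, Ea = 50.0 kJ mol⁻¹)
    partner + free catalyst + left-handed substrate → free catalyst + left-handed product (k = 85.0 L² mol⁻² s⁻¹, Ea = 46.0 kJ mol⁻¹)
    partner ⇌ dormant form (K = 7.80, k = 0.0430 s⁻¹, Ea = 96.0 kJ mol⁻¹, ΔH = −2.00 kJ mol⁻¹)
    (constants at 90 °C)

Divide by the pace: midnight's yield is worth 22.8 min, summer's 61.0 min, more than its 40 min. In midnight free catalyst stood at 5.96% of its charge after 20.0 min, while left-handed product went from 5.02% then to 6.09% at 40.0 min. In summer free catalyst stood at 46.4% of its charge after 20.0 min and 21.5% at 40.0 min, while left-handed product went from 8.46% to 16.3%.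

Take midnight's flask at 120 °C: the pace, read at 105 °C and carried unchanged, gives 9.53% again. The computed flask gives 1.19%, worth 4.46 min of delta pace, with free catalyst at 0% at the end.

The readings are calculated on assumed constants, noise included.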